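The target joins ring A (2,6-dihydroxyphenyl) and ring B (4-hydroxy-3-methoxyphenyl) through a nine-carbon chain, C1 (ketone on ring A) to C9 (benzylic CH2 on ring B). It has no stereocentre and no ring beyond the two arenes.
Retrosynthesis: C2–C3 and C7–C8 are raised to double bonds and the two ring A phenols are masked as benzyl ethers. Both double bonds are then cut at once, and the vinyl ketone is traced back to an acetophenone.
Enabling feature: the two cuts frame exactly five carbons, C3–C7, which is the skeleton of an opened cyclopentene. Ring A–C1–C2 is then an aryl vinyl ketone and C8–C9–ring B is eugenol, each less its terminal CH2.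
Forward: 2',6'-dihydroxyacetophenone is benzylated and alpha-methylenated to the enone. One metathesis pot joins the enone to cyclopentene (C2=C3), then the opened chain to eugenol (C7=C8). One hydrogenation saturates the chain and frees ring A; no ring is formed at any stage.
Stereochemistry: there is none to set, and the geometry of the two transient alkenes is erased in the last step.

Key step: step 3

Assumption: 8 is named and drawn as its (2E,7E) isomer. Any 7Z isomer formed beside it is carried on, because step 4 removes both double bonds.

Step 1
Reactants: 1 2',6'-dihydroxyacetophenone
Product: 2 1-[2,6-bis(benzyloxy)phenyl]ethan-1-one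
Conditions: BnBr (2.5 equiv), K2CO3 (4 equiv), DMF, 70 °C
Reagents that add atoms: benzyl bromide, BrCc1ccccc1
Why: Double Williamson ether synthesis, in which carbonate in hot DMF overcomes the hydrogen bonds of both phenols to the ketone and the phenoxides are O-benzylated by SN2, a standard protection that leaves the methyl ketone untouched.

Step 2
Reactants: 2 1-[2,6-bis(benzyloxy)phenyl]ethan-1-one
Product: 4 1-[2,6-bis(benzyloxy)phenyl]prop-2-en-1-one, via Mannich base 3 (not isolated)
Conditions: (CH2O)n (4 equiv in two portions), iPr2NH·CF3CO2H (1 equiv), CF3CO2H (10 mol %), THF, reflux; product kept cold and used promptly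
Reagents that add atoms: paraformaldehyde (reacts as formaldehyde), C=O; diisopropylammonium trifluoroacetate, CC(C)[NH2+]C(C)C.[O-]C(=O)C(F)(F)F (its amine unit sits only in 3 and is lost again on the way to 4)
Why: Mannich alpha-methylenation, an established one-pot procedure for aryl methyl ketones, in which the enol of 2 (only one enolisable carbon) attacks the iminium ion formed in situ to give 3, whose bulky protonated amino group leaves by beta-elimination under the same conditions, the benzyl ethers being inert to the weak acid.

Step 3
Reactants: 4 1-[2,6-bis(benzyloxy)phenyl]prop-2-en-1-one; 5 cyclopentene; 6 eugenol (4-allyl-2-methoxyphenol)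
Product: 8 (2E,7E)-1-[2,6-bis(benzyloxy)phenyl]-9-(4-hydroxy-3-methoxyphenyl)nona-2,7-dien-1-one, via octadienone 7 (not isolated)
Conditions: (a) 5 (15 equiv, 2.5 M), second-generation Hoveyda–Grubbs catalyst RuCl2(SIMes)(=CH-C6H4-2-OiPr) (2.5 mol %; SIMes = 1,3-dimesitylimidazolidin-2-ylidene), 1,4-benzoquinone (10 mol %), CH2Cl2, 20 °C, 4 (1 equiv) added over 3 h; (b) 6 (5 equiv), same catalyst (2.5 mol %), dilution with toluene to 0.01 M, 45 °C, slow Ar stream carrying off 5 and ethene, stopped when the homologues have collapsed; ethyl vinyl ether quench
Reagents that add atoms: none
Why: Proposed new method: in stage a the propagating ruthenium alkylidene opens 5 by the Chauvin [2+2]/retro-[2+2] sequence and the alkyl-substituted carbene so formed is trapped by the electron-poor vinyl group of 4, which sets the conjugated C2=C3 bond and gives 7 plus homologues holding further C5H8 units, while the high concentration of 5 (above its ceiling concentration) and the slow feed of 4 keep a second molecule of 4 away from the same C5 unit. In stage b dilution, warming and removal of 5 turn the low-strain ring opening around, so that every non-conjugated 1,6-diene repeat back-bites to cyclopentene, whereas the last C5 unit stays because its loss would have to pass through an acyl-substituted ruthenium carbene at C2, and the carbene left at C7 is capped by the excess of 6 to form C7=C8 with loss of ethene. The closest known reaction types are ring-opening cross-metathesis of cyclopentene or cyclohexene with acrylates and enones (which caps both ends alike), chain-transfer ring-opening metathesis polymerisation with equilibrium depolymerisation of polypentenamer, and cross-metathesis of eugenol with acrylates, but capping of one opened ring by two different partners in one pot is without precedent. No ring is closed and no stereocentre is formed; C2=C3 should be E under thermodynamic control and the geometry at C7=C8 does not matter because step 4 saturates both bonds. The selectivity needed is hetero-capping with exactly one C5 insertion, and it is secured by the reactivity gap between the enone terminus (limiting, used up before 6 enters, hence no direct coupling of 4 with 6, and inert once conjugated) and the allylarene terminus (in excess, reversible, so mismatched pairings are corrected) together with the small strain of 5. The phosphine-free catalyst rules out conjugate addition of PCy3 to 4, 1,4-benzoquinone holds back ruthenium hydride double-bond migration that would shift the chain length or conjugate the allyl group with ring B, and the benzyl ethers keep the ortho oxygens of ring A from adding to C3.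

Step 4
Reactants: 8 (2E,7E)-1-[2,6-bis(benzyloxy)phenyl]-9-(4-hydroxy-3-methoxyphenyl)nona-2,7-dien-1-one
Product: 10 1-(2,6-dihydroxyphenyl)-9-(4-hydroxy-3-methoxyphenyl)nonan-1-one, via saturated dibenzyl ether 9 (not isolated)
Conditions: H2 (1 atm), 10% Pd/C, EtOAc–EtOH 1:1, rt
Reagents that add atoms: none
Why: Catalytic hydrogenation combined with O-benzyl hydrogenolysis, both routine over Pd/C, in which the two disubstituted alkenes should be saturated faster than the benzyl ethers are cleaved, so the ortho phenols of ring A appear only when no Michael acceptor is left, while the hindered and later doubly hydrogen-bonded aryl ketone and the methyl ether of ring B resist at 1 atm and room temperature.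

Compound list
1 | 2',6'-dihydroxyacetophenone | CC(=O)c1c(O)cccc1O | starting material
2 | 1-[2,6-bis(benzyloxy)phenyl]ethan-1-one | CC(=O)c1c(OCc2ccccc2)cccc1OCc1ccccc1 | intermediate
3 | 1-[2,6-bis(benzyloxy)phenyl]-3-[di(propan-2-yl)amino]propan-1-one (Mannich base, formed and consumed in step 2) | CC(C)N(CCC(=O)c1c(OCc2ccccc2)cccc1OCc1ccccc1)C(C)C | intermediate
4 | 1-[2,6-bis(benzyloxy)phenyl]prop-2-en-1-one | C=CC(=O)c1c(OCc2ccccc2)cccc1OCc1ccccc1 | intermediate
5 | cyclopentene | C1=CCCC1 | starting material
6 | eugenol (4-allyl-2-methoxyphenol) | COc1cc(CC=C)ccc1O | starting material
7 | (2E)-1-[2,6-bis(benzyloxy)phenyl]octa-2,7-dien-1-one (simplest member of the stage a mixture, formed and consumed in step 3) | C=CCCC/C=C/C(=O)c1c(OCc2ccccc2)cccc1OCc1ccccc1 | intermediate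
8 | (2E,7E)-1-[2,6-bis(benzyloxy)phenyl]-9-(4-hydroxy-3-methoxyphenyl)nona-2,7-dien-1-one | COc1cc(C/C=C/CCC/C=C/C(=O)c2c(OCc3ccccc3)cccc2OCc2ccccc2)ccc1O | intermediate
9 | 1-[2,6-bis(benzyloxy)phenyl]-9-(4-hydroxy-3-methoxyphenyl)nonan-1-one (formed and consumed in step 4) | COc1cc(CCCCCCCCC(=O)c2c(OCc3ccccc3)cccc2OCc2ccccc2)ccc1O | intermediate
10 | 1-(2,6-dihydroxyphenyl)-9-(4-hydroxy-3-methoxyphenyl)nonan-1-one (CNP0118788.0) | COc1cc(CCCCCCCCC(=O)c2c(O)cccc2O)ccc1O | target

Total steps: 4. Longest linear sequence: 4 steps (1 → 2 → 4 → 8 → 10); 5 and 6 are bought.

Steps most likely to fail

Step 3. Several processes could spoil the step.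
- Two enone molecules may cap the same C5 unit in stage a.
- The trimming in stage b may stop short and leave extra C5H8 units, or run past the last C5 unit through the acyl carbene.
- Double bonds may migrate before metathesis and shift the chain length by one carbon.
- The catalyst may die through its methylidene form.

The fallback uses known chemistry, sets out from 6 and 2, and rejoins the route at 8. Cross-metathesis of 6 with an excess of commercial hex-5-enal uses the same ruthenium catalyst with 1,4-benzoquinone in CH2Cl2 at 40 °C. It is an ordinary coupling of two unhindered terminal alkenes steered by stoichiometry. It would give (5E)-7-(4-hydroxy-3-methoxyphenyl)hept-5-enal F1, which holds C3 to C9 and ring B. Ketone 2 is deprotonated with LDA (THF, −78 °C) to lithium 1-[2,6-bis(benzyloxy)phenyl]ethenolate F2. A little over two equivalents are used, one being spent on the phenol proton. Directed aldol addition to F1 gives racemic (7E)-1-[2,6-bis(benzyloxy)phenyl]-3-hydroxy-9-(4-hydroxy-3-methoxyphenyl)non-7-en-1-one F3. Acid-catalysed dehydration (cat. p-TsOH, toluene, 60 °C) then forms C2=C3 and delivers 8.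

Step 2. The vinyl ketone may polymerise in the hot medium, a second aminomethylation may occur, or the hindered ketone may enolise too slowly. The fallback sets out from 2 and returns at 4, and it separates the C–C bond formation from the elimination. Ketone 2 is heated with preformed Eschenmoser's salt (dimethyl(methylidene)ammonium iodide, MeCN, reflux). After basic work-up this gives 1-[2,6-bis(benzyloxy)phenyl]-3-(dimethylamino)propan-1-one F4, a storable amine purified by acid–base extraction. Iodomethane in Et2O precipitates {3-[2,6-bis(benzyloxy)phenyl]-3-oxopropyl}trimethylammonium iodide F5. Shaking F5 with aqueous NaHCO3/CH2Cl2 at room temperature releases 4 by Hofmann-type beta-elimination just before step 3, so the enone never meets heat or acid.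

Step 4. Benzyl ether cleavage may overtake saturation of the enone, so that a freed ortho phenol closes onto C3 by oxa-Michael addition. The aryl ketone may also be over-reduced, or ruthenium residues may poison the palladium. The fallback sets out from 8, passes through 9 (now isolated) and ends at 10. The alkenes alone are hydrogenated over Pd/C poisoned with diphenyl sulfide (H2 1 atm, EtOAc, rt), conditions that leave benzyl ethers and aryl ketones alone. The benzyl ethers are then removed without any reductant by BCl3 and pentamethylbenzene (CH2Cl2, −78 °C). Chelation to the carbonyl directs the Lewis acid to the two ortho ethers, and the methyl ether of ring B is spared at this temperature. No compound outside the list arises (entry F0).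

Further compounds
F1 | step 3 | (5E)-7-(4-hydroxy-3-methoxyphenyl)hept-5-enal | COc1cc(C/C=C/CCCC=O)ccc1O
F2 | step 3 | lithium 1-[2,6-bis(benzyloxy)phenyl]ethenolate | C=C([O-])c1c(OCc2ccccc2)cccc1OCc1ccccc1.[Li+]
F3 | step 3 | (7E)-1-[2,6-bis(benzyloxy)phenyl]-3-hydroxy-9-(4-hydroxy-3-methoxyphenyl)non-7-en-1-one (racemic) | COc1cc(C/C=C/CCCC(O)CC(=O)c2c(OCc3ccccc3)cccc2OCc2ccccc2)ccc1O
F4 | step 2 | 1-[2,6-bis(benzyloxy)phenyl]-3-(dimethylamino)propan-1-one | CN(C)CCC(=O)c1c(OCc2ccccc2)cccc1OCc1ccccc1
F5 | step 2 | {3-[2,6-bis(benzyloxy)phenyl]-3-oxopropyl}trimethylammonium iodide | C[N+](C)(C)CCC(=O)c1c(OCc2ccccc2)cccc1OCc1ccccc1.[I-]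
F0 | step 4 | none | none
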